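**Plan**

1. Retrosynthesis: the pinane CH2 bridge (C7) is traced back to a cyclobutanone. The two opposite cyclobutane bonds C7–C5 and C1–C6 are then cut together as an intramolecular ketene–alkene [2+2]. The ketene comes from a diazoketone on the spiro carbon (the Wolff shift makes C1–C2), the 4-methylpent-3-enyl chain from an enolate alkylation, and the pyran ring from a Michael addition/ketalisation of syncarpic acid.
2. Feature that allows the event: in the cyclobutane C1–C6–C5–C7 of the bicyclo[3.1.1]heptane, a CH2 (C7, a ketene carbonyl carbon at a higher oxidation level) lies opposite a CMe2 (C6, the end of a prenyl-type alkene). Both partners hang on the spiro carbon C2, three atoms apart (C2–C3–C4), and the charge-stabilising gem-dimethyl carbon steers the crossed, bridged mode.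
3. Forward order: enone ester → dihydropyran ring on the syncarpic core → quaternary C2 → diazoketone → six- and four-membered carbocycles of the pinane in one step → removal of the C7 carbonyl.
4. Stereochemistry: C4' (primes = chromene atoms) from a chiral bifunctional squaramide catalyst; C2 from alkylation anti to the C4' isopropyl group; C1 and C5 from C2 in the cycloaddition (C–O bond anti to the incoming CMe2 carbon).

Key step: step 7

Assumption: syncarpic acid (4) and the acyl ylide (2) are taken as catalogue compounds; the sense of induction of the squaramide in step 2 is assigned by analogy with aryl-substituted keto esters and must be confirmed (the quinidine-derived pseudoenantiomer gives the antipode).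

**Step 1**
Reactants: 1 2-methylpropanal; 2 ethyl 2-oxo-3-(triphenyl-λ5-phosphanylidene)propanoate
Product: 3 ethyl (E)-5-methyl-2-oxohex-3-enoate
Conditions: 2 (1.05 equiv), CH2Cl2, rt
Reagents that add atoms: none
Why: Wittig olefination of an aldehyde with a stabilised acyl ylide should give the E-configured β,γ-unsaturated α-keto ester.

**Step 2**
Reactants: 3 ethyl (E)-5-methyl-2-oxohex-3-enoate; 4 syncarpic acid
Product: 6 ethyl (4S)-6,6,8,8-tetramethyl-5,7-dioxo-4-(propan-2-yl)-5,6,7,8-tetrahydro-4H-chromene-2-carboxylate, via hemiketal 5 (not isolated)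
Conditions: quinine-derived squaramide [3-(3,5-bis(trifluoromethyl)anilino)-4-(9-deoxy-epi-quinin-9-ylamino)cyclobut-3-ene-1,2-dione] (5 mol %), CH2Cl2, rt; then TsOH·H2O (10 mol %), 40 °C
Reagents that add atoms: none
Why: Organocatalytic Michael addition of a cyclic 1,3-dione to a β,γ-unsaturated α-keto ester, in which the catalyst binds the 1,2-dicarbonyl unit and shields one enone face to set C4, followed by ring closure to hemiketal 5 and acid-catalysed loss of water to the conjugated enol ether.

**Step 3**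
Reactants: 6 ethyl (4S)-6,6,8,8-tetramethyl-5,7-dioxo-4-(propan-2-yl)-5,6,7,8-tetrahydro-4H-chromene-2-carboxylate
Product: 7 ethyl (4R)-6,6,8,8-tetramethyl-5,7-dioxo-4-(propan-2-yl)-3,4,5,6,7,8-hexahydro-2H-chromene-2-carboxylate (both C2 epimers)
Conditions: H2 (1 atm), Pd/C (10 wt % palladium on carbon), EtOAc, rt
Reagents that add atoms: none
Why: Catalytic hydrogenation should saturate the trisubstituted α-alkoxyacrylate C2=C3 bond and leave the tetrasubstituted vinylogous ester alkene and the hindered ketone; the C2 configuration does not matter because C2 becomes planar again in step 4.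

**Step 4**
Reactants: 7 ethyl (4R)-6,6,8,8-tetramethyl-5,7-dioxo-4-(propan-2-yl)-3,4,5,6,7,8-hexahydro-2H-chromene-2-carboxylate; 8 5-bromo-2-methylpent-2-ene
Product: 10 ethyl (2S,4R)-6,6,8,8-tetramethyl-2-(4-methylpent-3-en-1-yl)-5,7-dioxo-4-(propan-2-yl)-3,4,5,6,7,8-hexahydro-2H-chromene-2-carboxylate, via lithium enolate 9 (not isolated)
Conditions: LiN(iPr)2 (LDA, 1.1 equiv), THF, −78 °C; then 8 (2 equiv), DMPU, −78 → −20 °C
Reagents that add atoms: none
Why: Ester enolate alkylation, in which the planar α-alkoxy enolate 9 should be attacked by the primary bromide on the face opposite the C4 isopropyl group (held pseudoaxial by allylic strain with the C5 carbonyl), so the new chain ends trans and the ester cis to isopropyl at the quaternary C2.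

**Step 5**
Reactants: 10 ethyl (2S,4R)-6,6,8,8-tetramethyl-2-(4-methylpent-3-en-1-yl)-5,7-dioxo-4-(propan-2-yl)-3,4,5,6,7,8-hexahydro-2H-chromene-2-carboxylate
Product: 11 (2S,4R)-6,6,8,8-tetramethyl-2-(4-methylpent-3-en-1-yl)-5,7-dioxo-4-(propan-2-yl)-3,4,5,6,7,8-hexahydro-2H-chromene-2-carboxylic acid
Conditions: LiOH·H2O (3 equiv), THF/MeOH/H2O, 40 °C; then 1 M HCl, 0 °C, to pH 3
Reagents that add atoms: lithium hydroxide, [Li+].[OH-]
Why: Saponification of the ethyl ester; the α-alkoxy acid has no β-leaving group and the non-enolisable dione part should be inert to hydroxide at this temperature.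

**Step 6**
Reactants: 11 (2S,4R)-6,6,8,8-tetramethyl-2-(4-methylpent-3-en-1-yl)-5,7-dioxo-4-(propan-2-yl)-3,4,5,6,7,8-hexahydro-2H-chromene-2-carboxylic acid
Product: 13 (2S,4R)-2-(2-diazoacetyl)-6,6,8,8-tetramethyl-2-(4-methylpent-3-en-1-yl)-4-(propan-2-yl)-3,4-dihydro-2H-chromene-5,7(6H,8H)-dione, via acid chloride 12 (not isolated)
Conditions: Me2C=C(Cl)NMe2 (1.2 equiv), CH2Cl2, 0 °C → rt; then CH2N2 (3 equiv), Et2O, 0 °C
Reagents that add atoms: diazomethane, C=[N+]=[N-]
Why: First half of an Arndt–Eistert homologation, in which neutral chlorination with the α-chloroenamine avoids HCl at the trisubstituted alkene and acid chloride 12 (no α-hydrogen, so no ketene at this stage) acylates diazomethane.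

**Step 7**
Reactants: 13 (2S,4R)-2-(2-diazoacetyl)-6,6,8,8-tetramethyl-2-(4-methylpent-3-en-1-yl)-4-(propan-2-yl)-3,4-dihydro-2H-chromene-5,7(6H,8H)-dione
Product: 15 (1S,2S,4'R,5S)-6,6,6',6',8',8'-hexamethyl-4'-(propan-2-yl)-3',4'-dihydrospiro[bicyclo[3.1.1]heptane-2,2'-chromene]-5',7,7'(6'H,8'H)-trione, via ketene 14 (not isolated)
Conditions: hν (450 nm LEDs), PhMe (0.005 M), 80 °C
Reagents that add atoms: none
Why: Light-induced Wolff rearrangement of the s-cis diazoketone (loss of N2 with 1,2-shift of the quaternary C2, which keeps its configuration) gives aldoketene 14, whose electrophilic central carbon is then attacked by the trisubstituted alkene in a thermal, concerted but asynchronous ketene–alkene [2+2] cycloaddition. The closest known reaction type is the intramolecular cycloaddition of ketenes tethered by three atoms to a 2-methylprop-1-enyl group, which gives 6,6-dimethylbicyclo[3.1.1]heptan-7-ones. The bond from the ketene carbonyl carbon to the alkene CH closes the six-membered ring (6-exo with respect to the alkene) and the bond from the ketene α-carbon to CMe2 closes the four-membered ring across it, so the bridged and not the fused bicycle should form because the positive charge of the transition state sits on the carbon that carries the two methyl groups. Both new bridgehead centres are fixed together relative to the spiro carbon: in the cyclohexene-like half-chair of the first closure the allylic C2–O bond should take the pseudoaxial site and the CMe2 carbon, pseudoaxial on the opposite face, should bond to the ketene α-carbon anti to oxygen, which puts O syn to the carbonyl bridge and the pyran CH2 syn to the CMe2 bridge as in 18. The step needs Wolff shift over carbene cyclopropanation (metal-free direct excitation), cycloaddition over ketene dimerisation (high dilution) and an untouched β-alkoxyenone (it does not absorb at 450 nm).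

**Step 8**
Reactants: 15 (1S,2S,4'R,5S)-6,6,6',6',8',8'-hexamethyl-4'-(propan-2-yl)-3',4'-dihydrospiro[bicyclo[3.1.1]heptane-2,2'-chromene]-5',7,7'(6'H,8'H)-trione
Product: 16 N'-[(1R,2S,4'R,5S)-6,6,6',6',8',8'-hexamethyl-5',7'-dioxo-4'-(propan-2-yl)-3',4',5',6',7',8'-hexahydrospiro[bicyclo[3.1.1]heptane-2,2'-chromen]-7-ylidene]-4-methylbenzenesulfonohydrazide
Conditions: TsNHNH2 (1.1 equiv), AcOH (cat.), MeOH, 40 °C
Reagents that add atoms: 4-methylbenzenesulfonohydrazide, Cc1ccc(cc1)S(=O)(=O)NN
Why: Hydrazone condensation should take place only at the strained cyclobutanone, because the ketone flanked by two quaternary carbons and the vinylogous ester carbonyl are much less reactive.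

**Step 9**
Reactants: 16 N'-[(1R,2S,4'R,5S)-6,6,6',6',8',8'-hexamethyl-5',7'-dioxo-4'-(propan-2-yl)-3',4',5',6',7',8'-hexahydrospiro[bicyclo[3.1.1]heptane-2,2'-chromen]-7-ylidene]-4-methylbenzenesulfonohydrazide
Product: 18 (1S,2S,4'R,5R)-6,6,6',6',8',8'-hexamethyl-4'-(propan-2-yl)-3',4'-dihydrospiro[bicyclo[3.1.1]heptane-2,2'-chromene]-5',7'(6'H,8'H)-dione, via N-boryl tosylhydrazine 17 (not isolated)
Conditions: catecholborane (2 equiv), CHCl3, 0 °C → rt; then NaOAc·3H2O, 60 °C
Reagents that add atoms: none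
Why: Tosylhydrazone reduction (a mild variant of the Wolff–Kishner deoxygenation), in which hydroboration of C=N gives 17 and acetate triggers loss of sulfinate to a diazene that extrudes N2 and leaves the CH2 bridge; no stereocentre is touched and elimination toward the bridgehead is excluded by the bicyclic frame.

**Compound list**

1 | 2-methylpropanal (isobutyraldehyde) | CC(C)C=O | starting material
2 | ethyl 2-oxo-3-(triphenyl-λ5-phosphanylidene)propanoate | CCOC(=O)C(=O)C=P(c1ccccc1)(c1ccccc1)c1ccccc1 | starting material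
3 | ethyl (E)-5-methyl-2-oxohex-3-enoate | CCOC(=O)C(=O)/C=C/C(C)C | intermediate
4 | syncarpic acid (2,2,4,4-tetramethylcyclohexane-1,3,5-trione) | CC1(C)C(=O)CC(=O)C(C)(C)C1=O | starting material
5 | ethyl (4R)-2-hydroxy-6,6,8,8-tetramethyl-5,7-dioxo-4-(propan-2-yl)-3,4,5,6,7,8-hexahydro-2H-chromene-2-carboxylate (hemiketal, both C2 anomers, not isolated) | CC(C)[C@H]1CC(O)(C(=O)OCC)OC2=C1C(=O)C(C)(C)C(=O)C2(C)C | intermediate
6 | ethyl (4S)-6,6,8,8-tetramethyl-5,7-dioxo-4-(propan-2-yl)-5,6,7,8-tetrahydro-4H-chromene-2-carboxylate | CC(C)[C@H]1C=C(C(=O)OCC)OC2=C1C(=O)C(C)(C)C(=O)C2(C)C | intermediate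
7 | ethyl (4R)-6,6,8,8-tetramethyl-5,7-dioxo-4-(propan-2-yl)-3,4,5,6,7,8-hexahydro-2H-chromene-2-carboxylate (both C2 epimers) | CC(C)[C@H]1CC(C(=O)OCC)OC2=C1C(=O)C(C)(C)C(=O)C2(C)C | intermediate
8 | 5-bromo-2-methylpent-2-ene | CC(C)=CCCBr | starting material
9 | lithium enolate of 7 (not isolated) | CC(C)[C@H]1CC(=C([O-])OCC)OC2=C1C(=O)C(C)(C)C(=O)C2(C)C.[Li+] | intermediate
10 | ethyl (2S,4R)-6,6,8,8-tetramethyl-2-(4-methylpent-3-en-1-yl)-5,7-dioxo-4-(propan-2-yl)-3,4,5,6,7,8-hexahydro-2H-chromene-2-carboxylate | CC(C)[C@H]1C[C@](C(=O)OCC)(CCC=C(C)C)OC2=C1C(=O)C(C)(C)C(=O)C2(C)C | intermediate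
11 | (2S,4R)-6,6,8,8-tetramethyl-2-(4-methylpent-3-en-1-yl)-5,7-dioxo-4-(propan-2-yl)-3,4,5,6,7,8-hexahydro-2H-chromene-2-carboxylic acid | CC(C)[C@H]1C[C@](C(=O)O)(CCC=C(C)C)OC2=C1C(=O)C(C)(C)C(=O)C2(C)C | intermediate
12 | (2S,4R)-6,6,8,8-tetramethyl-2-(4-methylpent-3-en-1-yl)-5,7-dioxo-4-(propan-2-yl)-3,4,5,6,7,8-hexahydro-2H-chromene-2-carbonyl chloride (not isolated) | CC(C)[C@H]1C[C@](C(=O)Cl)(CCC=C(C)C)OC2=C1C(=O)C(C)(C)C(=O)C2(C)C | intermediate
13 | (2S,4R)-2-(2-diazoacetyl)-6,6,8,8-tetramethyl-2-(4-methylpent-3-en-1-yl)-4-(propan-2-yl)-3,4-dihydro-2H-chromene-5,7(6H,8H)-dione | CC(C)[C@H]1C[C@](C(=O)C=[N+]=[N-])(CCC=C(C)C)OC2=C1C(=O)C(C)(C)C(=O)C2(C)C | intermediate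
14 | (2S,4R)-6,6,8,8-tetramethyl-2-(4-methylpent-3-en-1-yl)-2-(2-oxoethenyl)-4-(propan-2-yl)-3,4-dihydro-2H-chromene-5,7(6H,8H)-dione (ketene, not isolated) | CC(C)[C@H]1C[C@](C=C=O)(CCC=C(C)C)OC2=C1C(=O)C(C)(C)C(=O)C2(C)C | intermediate
15 | (1S,2S,4'R,5S)-6,6,6',6',8',8'-hexamethyl-4'-(propan-2-yl)-3',4'-dihydrospiro[bicyclo[3.1.1]heptane-2,2'-chromene]-5',7,7'(6'H,8'H)-trione | CC(C)[C@H]1C[C@]2(CC[C@@H]3C(=O)[C@H]2C3(C)C)OC2=C1C(=O)C(C)(C)C(=O)C2(C)C | intermediate
16 | 7-tosylhydrazone of 15, (1R,2S,4'R,5S), C=N geometry not fixed | CC(C)[C@H]1C[C@]2(CC[C@@H]3C(=NNS(=O)(=O)c4ccc(C)cc4)[C@H]2C3(C)C)OC2=C1C(=O)C(C)(C)C(=O)C2(C)C | intermediate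
17 | N-(1,3,2-benzodioxaborol-2-yl)-N'-tosylhydrazine at C7 of the spiro skeleton (hydroboration adduct of 16, not isolated) | CC(C)[C@H]1C[C@]2(CC[C@@H]3C(N(B4Oc5ccccc5O4)NS(=O)(=O)c4ccc(C)cc4)[C@H]2C3(C)C)OC2=C1C(=O)C(C)(C)C(=O)C2(C)C | intermediate
18 | (1S,2S,4'R,5R)-6,6,6',6',8',8'-hexamethyl-4'-(propan-2-yl)-3',4'-dihydrospiro[bicyclo[3.1.1]heptane-2,2'-chromene]-5',7'(6'H,8'H)-dione (CNP0534730.2) | CC(C)[C@H]1C[C@]2(CC[C@@H]3C[C@H]2C3(C)C)OC2=C1C(=O)C(C)(C)C(=O)C2(C)C | target

**Step count and risks**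

Total: 9 steps. Longest linear sequence: 9 steps (1 + 2 → 18).

Steps most likely to fail:

1. Step 7. The ring closure may show poor facial selectivity, with the CMe2 bridge forming on the side of the ring oxygen: that arrangement is the less crowded one in the product, and only the early half-chair argument speaks for the wanted one. Carbene-type cyclopropanation of the alkene may also compete with the Wolff shift. The fallback sets out from 4 and 1 and gives up the late ring construction. Knoevenagel condensation (ethylenediammonium diacetate cat., PhMe, 80 °C) gives the heterodiene 2,2,4,4-tetramethyl-6-(2-methylpropylidene)cyclohexane-1,3,5-trione F1 in the presence of purchased (1R,5R)-(+)-β-pinene. An inverse-electron-demand hetero-Diels–Alder reaction on the alkene face away from the gem-dimethyl bridge then forms the spiro pyran. It comes back at 18, which must be separated from its C4' epimer because this reaction does not control C4'.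

2. Step 4. The basic enolate may eliminate HBr from the homoallylic bromide, and C-alkylation at the fully substituted carbon may be slow. The fallback sets out from 7. Enolate 9 is alkylated with the far more reactive allyl bromide to give ethyl (2S,4R)-2-allyl-6,6,8,8-tetramethyl-5,7-dioxo-4-(propan-2-yl)-3,4,5,6,7,8-hexahydro-2H-chromene-2-carboxylate F2. Hydroboration of the terminal alkene (9-BBN; then NaBO3·4H2O) gives the 3-hydroxypropyl compound F3, and oxidation with 1,1,1-triacetoxy-1,1-dihydro-1,2-benziodoxol-3(1H)-one gives the 3-oxopropyl aldehyde F4. Wittig reaction with isopropylidene(triphenyl)phosphorane comes back at 10.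

3. Step 9 (with step 8). Hydride delivery to the hindered C=N bond may be incomplete, the reagents may attack the other carbonyl groups, or the cyclobutyl diazene may fragment. The fallback sets out from 15. Reduction with NaBH4 (MeOH, −40 °C), selective for the strained ketone, gives the cyclobutanol (1R,2S,4'R,5S)-7-hydroxy-6,6,6',6',8',8'-hexamethyl-4'-(propan-2-yl)-3',4'-dihydrospiro[bicyclo[3.1.1]heptane-2,2'-chromene]-5',7'(6'H,8'H)-dione F5. Phenyl chlorothionoformate (pyridine, DMAP, CH2Cl2) gives the O-phenyl thionocarbonate F6. Barton–McCombie deoxygenation (Bu3SnH, AIBN, PhMe, 90 °C) comes back at 18.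

**Further compounds**

F1 | step 7 | 2,2,4,4-tetramethyl-6-(2-methylpropylidene)cyclohexane-1,3,5-trione | CC(C)C=C1C(=O)C(C)(C)C(=O)C(C)(C)C1=O
F2 | step 4 | ethyl (2S,4R)-2-allyl-6,6,8,8-tetramethyl-5,7-dioxo-4-(propan-2-yl)-3,4,5,6,7,8-hexahydro-2H-chromene-2-carboxylate | CC(C)[C@H]1C[C@](C(=O)OCC)(CC=C)OC2=C1C(=O)C(C)(C)C(=O)C2(C)C
F3 | step 4 | ethyl (2S,4R)-2-(3-hydroxypropyl)-6,6,8,8-tetramethyl-5,7-dioxo-4-(propan-2-yl)-3,4,5,6,7,8-hexahydro-2H-chromene-2-carboxylate | CC(C)[C@H]1C[C@](C(=O)OCC)(CCCO)OC2=C1C(=O)C(C)(C)C(=O)C2(C)C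
F4 | step 4 | ethyl (2S,4R)-6,6,8,8-tetramethyl-5,7-dioxo-2-(3-oxopropyl)-4-(propan-2-yl)-3,4,5,6,7,8-hexahydro-2H-chromene-2-carboxylate | CC(C)[C@H]1C[C@](C(=O)OCC)(CCC=O)OC2=C1C(=O)C(C)(C)C(=O)C2(C)C
F5 | step 9 | (1R,2S,4'R,5S)-7-hydroxy-6,6,6',6',8',8'-hexamethyl-4'-(propan-2-yl)-3',4'-dihydrospiro[bicyclo[3.1.1]heptane-2,2'-chromene]-5',7'(6'H,8'H)-dione (C7 epimers) | CC(C)[C@H]1C[C@]2(CC[C@@H]3C(O)[C@H]2C3(C)C)OC2=C1C(=O)C(C)(C)C(=O)C2(C)C
F6 | step 9 | O-phenyl thionocarbonate of F5 | CC(C)[C@H]1C[C@]2(CC[C@@H]3C(OC(=S)Oc4ccccc4)[C@H]2C3(C)C)OC2=C1C(=O)C(C)(C)C(=O)C2(C)C
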